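## Analysis of the target

Target 22 is a 1-aryl-1,2-dihydronaphthalene. In the numbering used here C1 carries the 4-hydroxy-3,5-dimethoxyphenyl ring, C2 the CH2OH group, C3 the formyl group and C4 is the vinylic CH; ring A runs C4a, C5 (H), C6 (OMe), C7 (OH), C8 (OMe), C8a, with C8a bonded to C1. Ring B (C1–C4, C4a, C8a) is the only non-aromatic ring, and its C3=C4 double bond is conjugated with the aldehyde on one side and with ring A on the other. There are two stereocentres, C1 (S) and C2 (R); they are neighbours, and the aryl group on C1 and the hydroxymethyl group on C2 lie on opposite faces of ring B (trans). Ring A and the pendant ring both show the 2,6-dimethoxyphenol pattern, so both can come from the same family of building blocks, but ring A is pentasubstituted and its C8 methoxy group crowds the diarylmethine carbon C1. The sensitive points are the enal, the two electron-rich free phenols, the doubly benzylic C1–H, and the fact that ring B is one oxidation away from a naphthalene, which would erase both stereocentres; strong oxidants and strong bases are therefore excluded late in the route. The difficulty is to set the trans pair C1/C2 at a crowded carbon and then to close ring B so that the alkene ends at C3=C4 and the one-carbon substituent on C3 at the aldehyde oxidation state. The strategy rests on C4: it is an unsubstituted CH between C4a of ring A and C3, which bears the formyl carbon. It can therefore be brought in as carbon monoxide between an arylpalladium at C4a and C3 of an enol ether, giving a C4 ketone next to a C3 methoxymethylene group, which is a masked form of the C3-formyl C3=C4 unit.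

## Retrosynthetic reasoning

22 from 20 and 19. No skeletal bond is cut. The enal of 22 is the product of an acid-induced allylic transposition of alcohol 20, in which the C4 hydroxyl leaves and the exocyclic enol ether carbon becomes the formyl carbon. The same acid removes the silyl ether and both acetal protecting groups by way of 21. Alcohol 20 is the 1,2-reduction product of ketone 19. The gain is that the enal and the free phenols appear only in the last operation.

19 from 17 and 18. The bonds C4a–C4 and C4–C3 are cut. C4 is chosen because it is the one atom of ring B with no substituent and no stereochemistry, so it can be a one-carbon building block, carbon monoxide 18. Cutting there leaves C1 and C2 with all their substituents in an open chain, where they can be set before the ring exists. The forward reaction must insert palladium into the C4a–O bond of triflate 17, take up 18 before the alkene, bond the acyl carbon to C3 and eliminate to the β-methoxy enone.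

17 from 16. The C3=CH(OMe) double bond is cut back to the aldehyde carbon of 16 (one-carbon Wittig homologation). This puts the nucleophilic alkene carbon exactly at C3 and carries the future formyl carbon as the enol ether carbon.

16 from 15 and 14. The bond from C2 to its CH2O carbon is cut. In 14, C2 is the α-carbon of an aldehyde, so an enamine-catalysed aldol with a one-carbon aldehyde installs the hydroxymethyl group and sets C2 under catalyst control. Silylation of 15 to 16 blocks retro-aldol and dehydration.

14 from 8 and 13. The C1–aryl bond is cut as an asymmetric conjugate addition of an arylboron reagent to an enal, which sets C1. The pendant ring is the nucleophile because 13 has no ortho substituents, whereas a ring A boronic acid would carry two ortho oxygens and would transmetalate poorly and protodeboronate.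

8 from 7, 6, 4, 2 and 1. Enal 8 comes from aldehyde 7 by a two-carbon olefination. Triflate 7 comes from salicylaldehyde 6, so the C4a oxygen is turned into the leaving group early and needs no protecting group of its own. 6 comes from phenol 4 by ortho-formylation; the two ortho positions of 4 are equivalent, so the regiochemistry is not in question. 4 comes from 2 through formate 3, which exchanges the formyl carbon of 1 for the C4a oxygen. 2 is the protected form of 1.

13 from 10 and 9. The C–B bond is made from the C–Br bond of 10, the protected form of 9.

## Alternatives that were turned down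

Alternative 1: The bonds C4a–C4 and C8a–C1 are cut at ring A together. In the forward step CsF turns silyl triflate A2 into the trioxygenated aryne, which inserts into the C–C bond of β-keto ester A3 to give keto ester A1. In its favour: one step attaches both carbon substituents to ring A, and the C8 methoxy group directs the enolate carbon to C4a and the aroyl group to C8a, so the regiochemistry is secure. It is more convergent at ring A than the chosen route and needs no transition metal. Against it: A1 has neither ring B nor a stereocentre. C1 arrives as a diaryl ketone, and C2, its CH2OH carbon and the formyl carbon are all missing. The ester carbon (C3) would need two new carbon–carbon bonds, and the natural continuation (condensation and aromatisation) leads to a naphthalene, the wrong oxidation level. A2 also needs several steps. The chosen strategy instead sets both stereocentres before the ring is closed and closes ring B directly at the right oxidation level.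

Alternative 2: The bonds C1–C2 and C4a–C8a are cut. In the forward step a triflimide-activated B-(o-tolyl)oxazaborolidine derived from α,α-diphenylprolinol binds the C8 carbonyl of trienedione A5 and promotes an intramolecular Diels–Alder reaction to the cis-fused octalindione A4. In its favour: ring B, a six-membered precursor of ring A, C1 and C2 are all formed in one step, the relative configuration comes from the alkene geometries and the absolute one from the catalyst. On bonds and stereocentres per step it is stronger than the chosen key step, which creates no stereocentre. Against it: ring A arrives as a cyclohexane-1,3-dione without the C7 oxygen. It needs oxidation at C7, dehydrogenation and selective methylation of the C6 and C8 oxygens with C7 left free, and the dehydrogenation must stop before ring B aromatises. The 1,3-dione of A5 is enolised, which deactivates the dienophile and competes for the Lewis acid. C3 comes as a silyloxymethyl group that has to be told apart from the one on C2 and oxidised. The chosen route brings ring A in fully substituted and aromatic and has two steps after ring closure.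

Alternative 3: The bonds C1–aryl and C2–C3 are cut. In the forward step [Rh(cod)Cl]2 with a BINAP enantiomer and KOH transfers the aryl group of 13 to C1 of enoate A7, and the rhodium enolate at C2 adds to the C3 keto ester to give hydroxy diester A6. In its favour: two bonds, ring B and the C1 stereocentre arise in one step. C2 is α to an ester and can be equilibrated to trans, and the C3 hydroxyl sits where dehydration gives the C3=C4 alkene. The endgame (dehydration, reduction of both esters, selective oxidation of the allylic alcohol, deprotection) is short. On step economy after the key step it is as strong as the chosen route, and on bonds per step it is stronger. Against it: the pyruvate arm of A7 is a benzylic α-keto ester and is largely enolised. Under KOH its C4 enolate can add to the neighbouring enoate (5-exo Michael addition to an indane), and the enolised ketone is a poor acceptor for the rhodium enolate, so simple protonation competes. Two different carbon chains have to be placed on adjacent positions of the tetra-oxygenated ring, and the two esters must be differentiated later. The chosen strategy uses the same aryl transfer on a simple enal, has no enolisable 1,2-dicarbonyl unit, and brings C3 in at the aldehyde oxidation state.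

Key step: step 12

Assumption: the enantiomer of the diene ligand in step 8 is the one that delivers the aryl group to the Re face of C1, judged by the accepted quadrant model of C2-symmetric diene–rhodium aryl complexes; the other enantiomer is used if the first run shows the opposite sense. Enol ether 17 and the exocyclic alkene of 19 are carried as E/Z mixtures, because both isomers converge in steps 12 and 14.

## Route

Step 1
Reactants: 1 syringaldehyde (4-hydroxy-3,5-dimethoxybenzaldehyde)
Product: 2 3,5-dimethoxy-4-(methoxymethoxy)benzaldehyde
Conditions: MOMCl, i-Pr2NEt, CH2Cl2, 0 °C to rt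
Reagents that add atoms: chloromethyl methyl ether, COCCl
Why: O-alkylation of the phenol (methoxymethyl protection); the acetal withstands the basic, organometallic and palladium steps and falls in the acid of step 14.

Step 2
Reactants: 2 3,5-dimethoxy-4-(methoxymethoxy)benzaldehyde
Product: 4 3,5-dimethoxy-4-(methoxymethoxy)phenol, via aryl formate 3 (not isolated)
Conditions: mCPBA, NaHCO3, CH2Cl2, rt; then K2CO3, MeOH, rt
Reagents that add atoms: 3-chloroperbenzoic acid, O=C(OO)c1cccc(Cl)c1
Why: Baeyer–Villiger (Dakin-type) oxidation; the electron-rich aryl group migrates to give formate 3, which mild methanolysis cleaves, and the buffer keeps the acetal intact.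

Step 3
Reactants: 4 3,5-dimethoxy-4-(methoxymethoxy)phenol
Product: 6 6-hydroxy-2,4-dimethoxy-3-(methoxymethoxy)benzaldehyde, via salicyl alcohol 5 (not isolated)
Conditions: MgCl2, Et3N, (CH2O)n, MeCN, reflux
Reagents that add atoms: formaldehyde (as paraformaldehyde), C=O
Why: Casnati–Skattebøl ortho-formylation; the magnesium phenoxide delivers formaldehyde to the ortho carbon only and a second formaldehyde oxidises alcohol 5 by hydride transfer. The two ortho positions of 4 are equivalent, so only one regioisomer can form.

Step 4
Reactants: 6 6-hydroxy-2,4-dimethoxy-3-(methoxymethoxy)benzaldehyde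
Product: 7 2-formyl-3,5-dimethoxy-4-(methoxymethoxy)phenyl trifluoromethanesulfonate
Conditions: Tf2O, pyridine, CH2Cl2, −10 °C
Reagents that add atoms: trifluoromethanesulfonic anhydride, O=S(=O)(OS(=O)(=O)C(F)(F)F)C(F)(F)F
Why: O-sulfonylation of the phenol; the C4a oxygen becomes the leaving group for step 12 at once and needs no separate protecting group. Aryl triflates tolerate the neutral, weakly basic and low-temperature conditions of steps 5 to 11.

Step 5
Reactants: 7 2-formyl-3,5-dimethoxy-4-(methoxymethoxy)phenyl trifluoromethanesulfonate
Product: 8 3,5-dimethoxy-4-(methoxymethoxy)-2-[(E)-3-oxoprop-1-enyl]phenyl trifluoromethanesulfonate (ring A cinnamaldehyde)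
Conditions: Ph3P=CHCHO, toluene, 80 °C
Reagents that add atoms: (triphenylphosphoranylidene)acetaldehyde, O=CC=P(c1ccccc1)(c1ccccc1)c1ccccc1
Why: Wittig olefination with a stabilised formyl ylide gives the (E)-enal; the ortho triflate makes the hindered aldehyde more electrophilic, and the product enal is less electrophilic, which limits a second homologation.

Step 6
Reactants: 9 4-bromo-2,6-dimethoxyphenol
Product: 10 5-bromo-1,3-dimethoxy-2-(methoxymethoxy)benzene
Conditions: MOMCl, i-Pr2NEt, CH2Cl2, 0 °C to rt
Reagents that add atoms: chloromethyl methyl ether, COCCl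
Why: Methoxymethyl protection of the phenol, needed because a free phenol would quench the aryllithium of step 7 and interfere in step 12.

Step 7
Reactants: 10 5-bromo-1,3-dimethoxy-2-(methoxymethoxy)benzene
Product: 13 [3,5-dimethoxy-4-(methoxymethoxy)phenyl]boronic acid, via aryllithium 11 (not isolated), via lithium triisopropoxyborate 12 (not isolated)
Conditions: n-BuLi, THF, −78 °C; B(Oi-Pr)3, −78 °C to rt; aq. NH4Cl
Reagents that add atoms: triisopropyl borate, CC(C)OB(OC(C)C)OC(C)C; water, O
Why: Bromine–lithium exchange is faster than ortho-metalation at −78 °C; the aryllithium is trapped by the borate and the mild ammonium chloride hydrolysis spares the acetal.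

Step 8
Reactants: 8 ring A cinnamaldehyde; 13 [3,5-dimethoxy-4-(methoxymethoxy)phenyl]boronic acid
Product: 14 2-[(1S)-1-[3,5-dimethoxy-4-(methoxymethoxy)phenyl]-3-oxopropyl]-3,5-dimethoxy-4-(methoxymethoxy)phenyl trifluoromethanesulfonate
Conditions: [RhCl(C2H4)2]2 (2.5 mol %), 2,5-diphenylbicyclo[2.2.2]octa-2,5-diene (single enantiomer, 5.5 mol %), KOH (0.2 equiv), dioxane/H2O 10:1, 30 °C
Reagents that add atoms: none
Why: Rhodium-catalysed asymmetric 1,4-addition (Hayashi–Miyaura reaction); with a chiral diene ligand the aryl–rhodium species adds to the alkene of the enal and not to the formyl group, and delivery of the aryl group to the Re face of C1 sets C1 as S. The triflate is inert to monovalent rhodium and to substoichiometric hydroxide at this temperature.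

Step 9
Reactants: 14 (S)-3,3-diarylpropanal
Product: 15 2-[(1S,2S)-1-[3,5-dimethoxy-4-(methoxymethoxy)phenyl]-2-(hydroxymethyl)-3-oxopropyl]-3,5-dimethoxy-4-(methoxymethoxy)phenyl trifluoromethanesulfonate
Conditions: aq. CH2O (37 %), (R)-2-[diphenyl(trimethylsilyloxy)methyl]pyrrolidine (20 mol %), pH 7 phosphate buffer, toluene, rt
Reagents that add atoms: formaldehyde, C=O
Why: Enamine-catalysed aldol reaction with formaldehyde (α-hydroxymethylation); the (E)-enamine takes up the electrophile on the face away from the diphenyl(silyloxy)methyl group, which with the (R)-catalyst sets C2 as drawn (S in this aldehyde, R in the target). In the A(1,3)-minimised enamine conformer the bulky ring A aryl group is expected to shield the opposite face, so substrate and catalyst should reinforce each other.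

Step 10
Reactants: 15 β-hydroxy aldehyde
Product: 16 2-[(1S,2S)-2-[[tert-butyl(dimethyl)silyl]oxymethyl]-1-[3,5-dimethoxy-4-(methoxymethoxy)phenyl]-3-oxopropyl]-3,5-dimethoxy-4-(methoxymethoxy)phenyl trifluoromethanesulfonate
Conditions: TBSCl, imidazole, CH2Cl2, 0 °C (crude 15 used at once)
Reagents that add atoms: tert-butyldimethylsilyl chloride, CC(C)(C)[Si](C)(C)Cl
Why: Silylation of the primary alcohol; it stops retro-aldol and dehydration of the β-hydroxy aldehyde, and imidazole at 0 °C is too weak a base to epimerise C2.

Step 11
Reactants: 16 silyloxy aldehyde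
Product: 17 2-[(1S,2R)-2-[[tert-butyl(dimethyl)silyl]oxymethyl]-1-[3,5-dimethoxy-4-(methoxymethoxy)phenyl]-4-methoxybut-3-enyl]-3,5-dimethoxy-4-(methoxymethoxy)phenyl trifluoromethanesulfonate (E/Z mixture at the enol ether)
Conditions: MeOCH2PPh3Cl, NaHMDS, THF, 0 °C; then 16, −78 to 0 °C
Reagents that add atoms: (methoxymethyl)triphenylphosphonium chloride, COC[P+](c1ccccc1)(c1ccccc1)c1ccccc1.[Cl-]
Why: Wittig methoxymethylenation; addition of the preformed ylide to the aldehyde at low temperature is faster than α-deprotonation, and a slight deficit of base leaves no amide to attack the triflate. The change of the C2 descriptor from S to R is a change of priorities only.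

Step 12
Reactants: 17 aryl triflate enol ether; 18 carbon monoxide
Product: 19 (3R,4S)-3-[[tert-butyl(dimethyl)silyl]oxymethyl]-4-[3,5-dimethoxy-4-(methoxymethoxy)phenyl]-5,7-dimethoxy-6-(methoxymethoxy)-2-(methoxymethylidene)-3,4-dihydronaphthalen-1(2H)-one (target numbering: C4 ketone, C3 methoxymethylene, 1S,2R)
Conditions: Pd(OAc)2 (10 mol %), dppp (12 mol %), Et3N, CO (20 bar), DMF, 80 °C
Reagents that add atoms: none
Why: Pd(OAc)2 and dppp are reduced in the flask to a zerovalent palladium complex, which inserts into the C4a–O bond of the triflate to give a cationic arylpalladium species; under carbon monoxide pressure this takes up 18, and migratory insertion gives the aroylpalladium complex whose acyl carbon is the future C4. The enol ether then coordinates and undergoes syn acylpalladation, in which the acyl carbon bonds to C3, the nucleophilic carbon of the enol ether, and palladium ends on the methoxy-bearing carbon. Syn β-hydride elimination of the only β-hydrogen available, the one on C3, releases β-methoxy enone 19, and Et3N returns the palladium hydride to the zerovalent state. The closest known reaction type is the carbonylative Heck cyclisation (cyclic acylpalladation) of ortho-alkenyl aryl halides and triflates to 2-alkylidene-1-indanones and 2-alkylidene-1-tetralones. Ring B is closed in the 6-exo-trig mode, the acyl carbon reaching C3 through the three-atom tether C8a–C1–C2. No stereocentre is created: C3 becomes trigonal, and C1 and C2 are untouched because neither hydrogen is activated by the new carbonyl group (C2–H is cross-conjugated) and Et3N is too weak a base to remove them. The step needs carbon monoxide insertion to outrun direct arylpalladation of the alkene (5-exo or 6-endo), and acyl transfer to C3 and not to the oxygen-bearing carbon (7-endo); the gas pressure and the chelating dppp ligand favour the first, and the low reactivity of a 1,2-disubstituted enol ether towards arylpalladium together with the tether length, which puts only C3 within reach of an unstrained four-centre insertion, should secure both. Both enol ether isomers of 17 lead to the same constitution.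

Step 13
Reactants: 19 β-methoxy enone
Product: 20 (3R,4S)-3-[[tert-butyl(dimethyl)silyl]oxymethyl]-4-[3,5-dimethoxy-4-(methoxymethoxy)phenyl]-5,7-dimethoxy-6-(methoxymethoxy)-2-(methoxymethylidene)-1,2,3,4-tetrahydronaphthalen-1-ol (mixture at the carbinol carbon C4 of the target numbering)
Conditions: NaBH4, CeCl3·7H2O, MeOH/THF, −20 to 0 °C; neutral work-up, used crude
Reagents that add atoms: none
Why: Luche 1,2-reduction of the vinylogous ester carbonyl; CeCl3 suppresses conjugate hydride addition, and the configuration of the new carbinol is irrelevant because step 14 removes it.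

Step 14
Reactants: 20 allylic alcohol
Product: 22 (1S,2R)-7-hydroxy-1-(4-hydroxy-3,5-dimethoxyphenyl)-2-(hydroxymethyl)-6,8-dimethoxy-1,2-dihydronaphthalene-3-carbaldehyde, via protected enal 21 (not isolated)
Conditions: 3 M aq. HCl/THF 1:3, rt then 45 °C
Reagents that add atoms: water, O
Why: Acid ionises the C4 hydroxyl (benzylic, para to the C7 oxygen, and conjugated with the enol ether) to an oxocarbenium ion; water adds at the former enol ether carbon and methanol is lost, giving the C3 formyl group and the C3=C4 alkene (hydrolytic allylic transposition of a reduced vinylogous ester). The same medium cleaves the silyl ether and both methoxymethyl acetals, and C1 and C2 are not enolisable positions of the product enal, so the trans pair is kept.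

## Compound list

1 | syringaldehyde (4-hydroxy-3,5-dimethoxybenzaldehyde) | COc1cc(C=O)cc(OC)c1O | starting material
2 | 3,5-dimethoxy-4-(methoxymethoxy)benzaldehyde | COCOc1c(OC)cc(C=O)cc1OC | intermediate
3 | 3,5-dimethoxy-4-(methoxymethoxy)phenyl formate | O=COc1cc(OC)c(OCOC)c(OC)c1 | intermediate
4 | 3,5-dimethoxy-4-(methoxymethoxy)phenol | COCOc1c(OC)cc(O)cc1OC | intermediate
5 | 2-(hydroxymethyl)-3,5-dimethoxy-4-(methoxymethoxy)phenol | COCOc1c(OC)cc(O)c(CO)c1OC | intermediate
6 | 6-hydroxy-2,4-dimethoxy-3-(methoxymethoxy)benzaldehyde | COCOc1c(OC)cc(O)c(C=O)c1OC | intermediate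
7 | 2-formyl-3,5-dimethoxy-4-(methoxymethoxy)phenyl trifluoromethanesulfonate | COCOc1c(OC)cc(OS(=O)(=O)C(F)(F)F)c(C=O)c1OC | intermediate
8 | 3,5-dimethoxy-4-(methoxymethoxy)-2-[(E)-3-oxoprop-1-enyl]phenyl trifluoromethanesulfonate | COCOc1c(OC)cc(OS(=O)(=O)C(F)(F)F)c(/C=C/C=O)c1OC | intermediate
9 | 4-bromo-2,6-dimethoxyphenol | COc1cc(Br)cc(OC)c1O | starting material
10 | 5-bromo-1,3-dimethoxy-2-(methoxymethoxy)benzene | COCOc1c(OC)cc(Br)cc1OC | intermediate
11 | [3,5-dimethoxy-4-(methoxymethoxy)phenyl]lithium | [Li]c1cc(OC)c(OCOC)c(OC)c1 | intermediate
12 | lithium triisopropoxy[3,5-dimethoxy-4-(methoxymethoxy)phenyl]borate | [Li+].COCOc1c(OC)cc(cc1OC)[B-](OC(C)C)(OC(C)C)OC(C)C | intermediate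
13 | [3,5-dimethoxy-4-(methoxymethoxy)phenyl]boronic acid | COCOc1c(OC)cc(B(O)O)cc1OC | intermediate
14 | 2-[(1S)-1-[3,5-dimethoxy-4-(methoxymethoxy)phenyl]-3-oxopropyl]-3,5-dimethoxy-4-(methoxymethoxy)phenyl trifluoromethanesulfonate | COc1cc([C@H](CC=O)c2c(OC)c(OCOC)c(OC)cc2OS(=O)(=O)C(F)(F)F)cc(OC)c1OCOC | intermediate
15 | 2-[(1S,2S)-1-[3,5-dimethoxy-4-(methoxymethoxy)phenyl]-2-(hydroxymethyl)-3-oxopropyl]-3,5-dimethoxy-4-(methoxymethoxy)phenyl trifluoromethanesulfonate | COc1cc([C@H]([C@@H](CO)C=O)c2c(OC)c(OCOC)c(OC)cc2OS(=O)(=O)C(F)(F)F)cc(OC)c1OCOC | intermediate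
16 | 2-[(1S,2S)-2-[[tert-butyl(dimethyl)silyl]oxymethyl]-1-[3,5-dimethoxy-4-(methoxymethoxy)phenyl]-3-oxopropyl]-3,5-dimethoxy-4-(methoxymethoxy)phenyl trifluoromethanesulfonate | COc1cc([C@H]([C@@H](CO[Si](C)(C)C(C)(C)C)C=O)c2c(OC)c(OCOC)c(OC)cc2OS(=O)(=O)C(F)(F)F)cc(OC)c1OCOC | intermediate
17 | 2-[(1S,2R)-2-[[tert-butyl(dimethyl)silyl]oxymethyl]-1-[3,5-dimethoxy-4-(methoxymethoxy)phenyl]-4-methoxybut-3-enyl]-3,5-dimethoxy-4-(methoxymethoxy)phenyl trifluoromethanesulfonate (E/Z mixture) | COc1cc([C@H]([C@@H](CO[Si](C)(C)C(C)(C)C)C=COC)c2c(OC)c(OCOC)c(OC)cc2OS(=O)(=O)C(F)(F)F)cc(OC)c1OCOC | intermediate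
18 | carbon monoxide | [C-]#[O+] | starting material
19 | (3R,4S)-3-[[tert-butyl(dimethyl)silyl]oxymethyl]-4-[3,5-dimethoxy-4-(methoxymethoxy)phenyl]-5,7-dimethoxy-6-(methoxymethoxy)-2-(methoxymethylidene)-3,4-dihydronaphthalen-1(2H)-one (alkene geometry not fixed) | COc1cc([C@H]2c3c(cc(OC)c(OCOC)c3OC)C(=O)C(=COC)[C@@H]2CO[Si](C)(C)C(C)(C)C)cc(OC)c1OCOC | intermediate
20 | (3R,4S)-3-[[tert-butyl(dimethyl)silyl]oxymethyl]-4-[3,5-dimethoxy-4-(methoxymethoxy)phenyl]-5,7-dimethoxy-6-(methoxymethoxy)-2-(methoxymethylidene)-1,2,3,4-tetrahydronaphthalen-1-ol (carbinol epimers) | COc1cc([C@H]2c3c(cc(OC)c(OCOC)c3OC)C(O)C(=COC)[C@@H]2CO[Si](C)(C)C(C)(C)C)cc(OC)c1OCOC | intermediate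
21 | (1S,2R)-2-[[tert-butyl(dimethyl)silyl]oxymethyl]-1-[3,5-dimethoxy-4-(methoxymethoxy)phenyl]-6,8-dimethoxy-7-(methoxymethoxy)-1,2-dihydronaphthalene-3-carbaldehyde | COc1cc([C@H]2c3c(cc(OC)c(OCOC)c3OC)C=C(C=O)[C@@H]2CO[Si](C)(C)C(C)(C)C)cc(OC)c1OCOC | intermediate
22 | (1S,2R)-7-hydroxy-1-(4-hydroxy-3,5-dimethoxyphenyl)-2-(hydroxymethyl)-6,8-dimethoxy-1,2-dihydronaphthalene-3-carbaldehyde | COc1cc([C@H]2c3c(cc(OC)c(O)c3OC)C=C(C=O)[C@@H]2CO)cc(OC)c1O | target

## Step count and least certain steps

Total: 14 steps. Longest linear sequence: 12 steps (steps 1 to 5, then 8 to 14); the boronic acid branch (steps 6 and 7) joins at step 8.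

Step 12 (key step). Most likely to go wrong: ring closure by the arylpalladium species before carbon monoxide is taken up (direct 5-exo or 6-endo arylation of the enol ether), acyl transfer to the oxygen-bearing alkene carbon (7-endo, to which a cationic palladium–dppp complex is electronically inclined), or re-addition of palladium hydride to the product with drift of the double bond into ring B and aromatisation, which would erase C1 and C2. Fallback, from 17 back to the route at 21: the acylpalladium species is intercepted by hydride instead of the alkene. Reductive carbonylation of the triflate (Pd(OAc)2, dppp, CO, Et3SiH, Et3N, DMF, 70 °C) gives the ring A aryl aldehyde F1, so C4 still comes from carbon monoxide. Brief treatment with dilute aqueous HCl in THF at 0 °C hydrolyses the enol ether to dialdehyde F2, in which C3 is the α-carbon of an aliphatic aldehyde and C2 is no longer epimerisable. Dibenzylammonium trifluoroacetate in warm toluene closes ring B by intramolecular aldol condensation of C3 onto the non-enolisable C4 aldehyde, giving 21, which is deprotected under the conditions of step 14 to 22.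

Step 8. Most likely to go wrong: slow insertion at a β-carbon whose aryl group is twisted out of plane, so that its two ortho substituents cover both faces of the alkene; protodeboronation of 13, 1,2-addition to the formyl group and loss of enantioselectivity would then take over, and prolonged exposure to hydroxide could hydrolyse the triflate. Fallback, from 6 back to the route at 14: the acceptor is made planar and the C4a oxygen is tied up as a lactone. Salicylaldehyde 6 with ethyl (triphenylphosphoranylidene)acetate in refluxing N,N-diethylaniline gives coumarin F3. Rhodium-catalysed asymmetric addition of 13 (Rh(acac)(C2H4)2, a Segphos enantiomer, dioxane/H2O, 60 °C), which is established for coumarins, gives dihydrocoumarin F4. LiBH4 opens the lactone to phenol alcohol F5, N-phenyltriflimide with Et3N sulfonylates the phenol only to give triflate alcohol F6, and Dess–Martin oxidation returns 14.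

Step 9. Most likely to go wrong: slow enamine formation from the hindered β,β-diaryl aldehyde, so that dehydration of the aldol to the α-methylene aldehyde and retro-aldol scrambling of C2 compete during the long reaction and during silylation. Fallback, from 6 (through F3 and F4 of the previous fallback) back to the route at 17: C2 is set by substrate control in the rigid lactone. The lithium enolate of F4 (LiHMDS, THF, −78 °C) takes up monomeric formaldehyde on the face away from the C1 aryl group to give trans hydroxymethyl lactone F7. Silylation gives F8, DIBAL-H at −78 °C gives lactol F9, and Wittig methoxymethylenation of the lactol (it reacts through its open hydroxy aldehyde form) gives phenol enol ether F10. N-phenyltriflimide with Et3N then gives 17.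

Step 11. Most likely to go wrong: deprotonation of the α-carbon of 16 by the basic ylide, leading to epimerisation at C2 or β-elimination of the silyloxy group, and attack of the ylide on the sulfonyl group of the triflate. Fallback, from 16 back to the route at 17: the enol ether is built without a strong base. Takai–Utimoto boryl olefination (CrCl2, Cl2CHBpin, LiI, THF) gives (E)-alkenyl boronate F11, and copper-promoted coupling with methanol (Cu(OAc)2, Et3N, MeOH, air, rt) gives the (E)-isomer of 17.

## Further compounds

F1 | step 12 | 2-[(1S,2R)-2-[[tert-butyl(dimethyl)silyl]oxymethyl]-1-[3,5-dimethoxy-4-(methoxymethoxy)phenyl]-4-methoxybut-3-enyl]-3,5-dimethoxy-4-(methoxymethoxy)benzaldehyde | COc1cc([C@H]([C@@H](CO[Si](C)(C)C(C)(C)C)C=COC)c2c(OC)c(OCOC)c(OC)cc2C=O)cc(OC)c1OCOC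
F2 | step 12 | dialdehyde from F1 (C3 as CH2CHO, formyl group on C4a; configuration as in 17) | COc1cc([C@H]([C@@H](CO[Si](C)(C)C(C)(C)C)CC=O)c2c(OC)c(OCOC)c(OC)cc2C=O)cc(OC)c1OCOC
F3 | step 8 | 5,7-dimethoxy-6-(methoxymethoxy)-2H-chromen-2-one | COCOc1c(OC)cc2oc(=O)ccc2c1OC
F4 | step 8 | (4S)-4-[3,5-dimethoxy-4-(methoxymethoxy)phenyl]-5,7-dimethoxy-6-(methoxymethoxy)chroman-2-one | COc1cc([C@@H]2CC(=O)Oc3cc(OC)c(OCOC)c(OC)c32)cc(OC)c1OCOC
F5 | step 8 | 2-[(1S)-1-[3,5-dimethoxy-4-(methoxymethoxy)phenyl]-3-hydroxypropyl]-3,5-dimethoxy-4-(methoxymethoxy)phenol | COc1cc([C@H](CCO)c2c(OC)c(OCOC)c(OC)cc2O)cc(OC)c1OCOC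
F6 | step 8 | 2-[(1S)-1-[3,5-dimethoxy-4-(methoxymethoxy)phenyl]-3-hydroxypropyl]-3,5-dimethoxy-4-(methoxymethoxy)phenyl trifluoromethanesulfonate | COc1cc([C@H](CCO)c2c(OC)c(OCOC)c(OC)cc2OS(=O)(=O)C(F)(F)F)cc(OC)c1OCOC
F7 | step 9 | (3S,4S)-4-[3,5-dimethoxy-4-(methoxymethoxy)phenyl]-3-(hydroxymethyl)-5,7-dimethoxy-6-(methoxymethoxy)chroman-2-one (trans) | COc1cc([C@H]([C@@H](CO)C2=O)c3c(OC)c(OCOC)c(OC)cc3O2)cc(OC)c1OCOC
F8 | step 9 | (3S,4S)-3-[[tert-butyl(dimethyl)silyl]oxymethyl]-4-[3,5-dimethoxy-4-(methoxymethoxy)phenyl]-5,7-dimethoxy-6-(methoxymethoxy)chroman-2-one | COc1cc([C@H]([C@@H](CO[Si](C)(C)C(C)(C)C)C2=O)c3c(OC)c(OCOC)c(OC)cc3O2)cc(OC)c1OCOC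
F9 | step 9 | lactol (chroman-2-ol) from F8, anomeric mixture, C1 and C2 as in 16 | COc1cc([C@H]([C@@H](CO[Si](C)(C)C(C)(C)C)C2O)c3c(OC)c(OCOC)c(OC)cc3O2)cc(OC)c1OCOC
F10 | step 9 | 2-[(1S,2R)-2-[[tert-butyl(dimethyl)silyl]oxymethyl]-1-[3,5-dimethoxy-4-(methoxymethoxy)phenyl]-4-methoxybut-3-enyl]-3,5-dimethoxy-4-(methoxymethoxy)phenol | COc1cc([C@H]([C@@H](CO[Si](C)(C)C(C)(C)C)C=COC)c2c(OC)c(OCOC)c(OC)cc2O)cc(OC)c1OCOC
F11 | step 11 | (E)-alkenyl pinacol boronate from 16 (CH=CH–Bpin in place of the formyl group; C1 and C2 as in 17) | COc1cc([C@H]([C@@H](CO[Si](C)(C)C(C)(C)C)/C=C/B3OC(C)(C)C(C)(C)O3)c2c(OC)c(OCOC)c(OC)cc2OS(=O)(=O)C(F)(F)F)cc(OC)c1OCOC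
A1 | alternative 1 | methyl 2-[2-[3,5-dimethoxy-4-(methoxymethoxy)benzoyl]-3,5-dimethoxy-4-(methoxymethoxy)phenyl]acetate | COC(=O)Cc1cc(OC)c(OCOC)c(OC)c1C(=O)c1cc(OC)c(OCOC)c(OC)c1
A2 | alternative 1 | 3,5-dimethoxy-4-(methoxymethoxy)-2-(trimethylsilyl)phenyl trifluoromethanesulfonate | COCOc1c(OC)cc(OS(=O)(=O)C(F)(F)F)c([Si](C)(C)C)c1OC
A3 | alternative 1 | methyl 3-[3,5-dimethoxy-4-(methoxymethoxy)phenyl]-3-oxopropanoate | COC(=O)CC(=O)c1cc(OC)c(OCOC)c(OC)c1
A4 | alternative 2 | cis-fused 1-aryl-2,3-bis(silyloxymethyl)octalin-6,8-dione with C3–C4 alkene | COc1cc([C@H]2[C@@H]3C(=O)CC(=O)C[C@@H]3C=C(CO[Si](C)(C)C(C)(C)C)[C@@H]2CO[Si](C)(C)C(C)(C)C)cc(OC)c1OCOC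
A5 | alternative 2 | acyclic aryl trienedione (Diels–Alder precursor; geometry of the terminal diene alkene left open) | COCOc1c(OC)cc(/C=C/C(=O)CC(=O)C/C=C/C(CO[Si](C)(C)C(C)(C)C)=CCO[Si](C)(C)C(C)(C)C)cc1OC
A6 | alternative 3 | dimethyl 1-aryl-3-hydroxytetralin-2,3-dicarboxylate | COCOc1c(OC)cc([C@H]2c3c(cc(OC)c(OCOC)c3OC)C[C@@](O)(C(=O)OC)[C@@H]2C(=O)OC)cc1OC
A7 | alternative 3 | methyl 3-[3,5-dimethoxy-2-[(E)-3-methoxy-3-oxoprop-1-enyl]-4-(methoxymethoxy)phenyl]-2-oxopropanoate | COC(=O)/C=C/c1c(OC)c(OCOC)c(OC)cc1CC(=O)C(=O)OC
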